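Which flask ends with more target, the one held cold for six minutes or the one given a warm minute and then a cold one? Count lifetimes of the starting material.

in all of them: starting material 10 mM

|  | reagent | free catalyst | temperature | remark | time |
|---|---|---|---|---|---|
| theta | 1.1 equiv | 2.4 mol% | 20 °C | run made earlier |  |
| north-west | 1.10 equiv | 1.2 mol% |  | at −20 °C throughout | 6.0 min |
| north-east | 1.10 equiv | 1.2 mol% |  | at 20 °C until 1.0 min, from then on at −20 °C | 2.0 min |

theta run (percent of the starting material charged)

| time / s | target / % | starting material / % |
|---|---|---|
| 10.0 | 8.4 | 89.8 |
| 15.0 | 13.9 | 84.3 |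
| 25.0 | 21.7 | 76.1 |
| 40.0 | 33.1 | 63.3 |

(standard deviation of a reading: 0.5 percentage points)

1. the flask that ends with the higher amount of target, in percent of the starting material charged, or "neither" when 2 percentage points or less lies between them (north-west / north-east / neither)
2. final target, as a percentage of the starting material charged, in north-west
3. final target, as a percentage of the starting material charged, in north-east

- the earlier runs do not show what temperature does; that part of a forecast is a guess
- no earlier run changes the charge of free catalyst; that part of a forecast is a guess

Take the lifetime τ of the starting material as the time in which it falls by a factor e, so a flask that spends time t at steady τ uses n = t/τ lifetimes and keeps exp(−n) of its charge. The last theta reading, 63.3% left after 40.0 s, gives τ = 87.5 s. Object that τ may drift as the reagent falls: the first reading gives 92.9 s, but it rests on a loss of 10.2% read with a scatter of 0.5 percentage points, so take τ as steady, a working fit to these readings and no more. Object next that the new flasks hold 1.2 mol% of free catalyst, not 2.4 mol%, and that no run shows what this does. Guess that τ grows in proportion, to the half-loaded warm lifetime 2.92 min.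

The warm minute of north-east then uses 0.343 lifetimes and leaves 71.0%. At the last theta reading, 90.2% of what was lost stood as target, so expect 26.2% target when the cold begins.

Object that the cold lifetime is unknown, since no run shows temperature. Call S the factor by which the cold stretches τ. North-west spends 6.0 min at Sτ and north-east spends 1.0 min at τ and 1.00 min at Sτ, so north-east uses more lifetimes if S exceeds 5.00. At that S its cold minute adds 0.0686 lifetimes. Commit to north-east, at a little above the warm figure.

The forecast says north-east, with 6% in north-west and 25% in north-east: "its warm minute outweighs six cold minutes unless the temperature dependence is very weak". My warm minute alone gives more than its whole north-east flask.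

North-east ends at 26.8% target and north-west at 5.10%, so north-east holds more, from these steps:

    starting material + free catalyst ⇌ catalyst intermediate A (K = 222 M⁻¹, k = 7270 M⁻¹ s⁻¹, Ea = 13.0 kJ mol⁻¹, ΔH = 8.00 kJ mol⁻¹)
    catalyst intermediate C → spent catalyst (k = 0.0110 s⁻¹, Ea = 86.0 kJ mol⁻¹)
    catalyst intermediate D → free catalyst + target (k = 3.96 s⁻¹, Ea = 58.0 kJ mol⁻¹)
    catalyst intermediate A ⇌ catalyst intermediate B (K = 5.50, k = 2.12 s⁻¹, Ea = 62.0 kJ mol⁻¹, ΔH = −37.0 kJ mol⁻¹)
    catalyst intermediate C → by-product + catalyst intermediate D (k = 2.96 s⁻¹, Ea = 60.0 kJ mol⁻¹)
    reagent + catalyst intermediate B ⇌ catalyst intermediate C (K = 59.1 M⁻¹, k = 243 M⁻¹ s⁻¹, Ea = 39.0 kJ mol⁻¹, ΔH = −89.0 kJ mol⁻¹)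
    (constants at 20 °C)

North-east has 8.10% of its catalyst spent at the end, against 0.302% in north-west, and its 72% of unbound starting material counts 0.324 lifetimes. North-west's 94% counts 0.0619 lifetimes, a cold lifetime of 97.3 min. North-east's 73.1% at the change of temperature gives a warm lifetime of 3.19 min, against the guessed 2.92 min, which puts S at 30.5, above the needed value. The same flask at 5 °C keeps 44% after 6.00 min, a lifetime of 7.31 min.

All runs come from a simulation for substances that don't exist; scatter was added.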